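The route rests on the C4–C5 bond of the heptane chain, formed by a reagent-controlled lithiation–borylation. The target's core is an anti-(3S,5S)-1,3-diol whose carbinol carbons C3 and C5 flank the lone methylene C4 and each carry a 2-arylethyl arm (guaiacyl ring via C1–C2, syringyl ring via C6–C7). Both carbinol carbons are therefore born as (+)-sparteine-ligated α-lithiated benzoates of two 3-arylpropanols and are stitched onto diborylmethane, which supplies C4. The first carbenoid gives a C1–C4 1,2-bis(boronic ester) in the flask, whose primary boron captures the C5 carbenoid; 1,2-migration forges C4–C5, and oxidation reveals the diol. The precursors are three achiral components.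

Key step: step 6

Remark (assumptions): the heptane chain is numbered C1 (bearing the 4-hydroxy-3-methoxyphenyl, guaiacyl, ring) to C7 (bearing the 4-hydroxy-3,5-dimethoxyphenyl, syringyl, ring), the target being the anti-(3S,5S)-diol; compounds 1, 4 and 9 and (+)-sparteine are taken as purchasable.

Step 1
Reactants: 1 3-(4-hydroxy-3-methoxyphenyl)propan-1-ol
Product: 2 3-(4-hydroxy-3-methoxyphenyl)propyl 2,4,6-triisopropylbenzoate
Conditions: 2,4,6-triisopropylbenzoic acid (1.2 equiv), PPh3, DIAD, THF, 0 °C → rt
Reagents that add atoms: 2,4,6-triisopropylbenzoic acid, CC(C)c1cc(C(C)C)c(C(=O)O)c(C(C)C)c1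
Why: Mitsunobu esterification, in which the carboxylic acid is by far the more acidic pronucleophile, so the primary alcohol should be esterified while the phenol stays free.

Step 2
Reactants: 2 3-(4-hydroxy-3-methoxyphenyl)propyl 2,4,6-triisopropylbenzoate
Product: 3 3-[3-methoxy-4-(triisopropylsilyloxy)phenyl]propyl 2,4,6-triisopropylbenzoate
Conditions: TIPSCl, imidazole, DMF, rt
Reagents that add atoms: chlorotriisopropylsilane (TIPSCl), CC(C)[Si](Cl)(C(C)C)C(C)C
Why: Standard silylation of a phenol; the aryl triisopropylsilyl ether should tolerate s-BuLi at −78 °C and mild perborate and fall to fluoride at the end.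

Step 3
Reactants: 4 4-allyl-2,6-dimethoxyphenol
Product: 5 (4-allyl-2,6-dimethoxyphenoxy)triisopropylsilane
Conditions: TIPSOTf, 2,6-lutidine, CH2Cl2, 0 °C → rt
Reagents that add atoms: triisopropylsilyl trifluoromethanesulfonate (TIPSOTf), CC(C)[Si](OS(=O)(=O)C(F)(F)F)(C(C)C)C(C)C
Why: Silylation with the silyl triflate, chosen because the phenol oxygen sits between two methoxy groups and needs the more reactive silyl donor.

Step 4
Reactants: 5 (4-allyl-2,6-dimethoxyphenoxy)triisopropylsilane
Product: 7 3-[3,5-dimethoxy-4-(triisopropylsilyloxy)phenyl]propan-1-ol, via B-alkyl-9-BBN adduct 6 (not isolated)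
Conditions: 9-BBN, THF, 0 °C → rt; then NaBO3·4H2O, H2O, rt
Reagents that add atoms: sodium perborate tetrahydrate (NaBO3·4H2O; anion drawn as its dimer, water of hydration left out), [Na+].[Na+].O[B-]1(O)OO[B-](O)(O)OO1
Why: Anti-Markovnikov hydroboration of the terminal alkene with the bulky borane followed by mild perborate oxidation (Brown hydroboration–oxidation), which should leave the aryl silyl ether intact.

Step 5
Reactants: 7 3-[3,5-dimethoxy-4-(triisopropylsilyloxy)phenyl]propan-1-ol
Product: 8 3-[3,5-dimethoxy-4-(triisopropylsilyloxy)phenyl]propyl 2,4,6-triisopropylbenzoate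
Conditions: 2,4,6-triisopropylbenzoic acid (1.2 equiv), PPh3, DIAD, THF, 0 °C → rt
Reagents that add atoms: 2,4,6-triisopropylbenzoic acid, CC(C)c1cc(C(C)C)c(C(=O)O)c(C(C)C)c1
Why: Mitsunobu esterification of an unhindered primary alcohol, the usual entry to the hindered benzoates used as carbenoid precursors.

Step 6
Reactants: 3 3-[3-methoxy-4-(triisopropylsilyloxy)phenyl]propyl 2,4,6-triisopropylbenzoate; 9 bis(4,4,5,5-tetramethyl-1,3,2-dioxaborolan-2-yl)methane (diborylmethane); 8 3-[3,5-dimethoxy-4-(triisopropylsilyloxy)phenyl]propyl 2,4,6-triisopropylbenzoate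
Product: 16 (3S,5S)-1-[3-methoxy-4-(triisopropylsilyloxy)phenyl]-7-[3,5-dimethoxy-4-(triisopropylsilyloxy)phenyl]heptane-3,5-diol, via guaiacyl lithiated benzoate 10 (not isolated), via first boronate complex 11 (not isolated), via 1,2-bis(boronic ester) 12 (not isolated), via syringyl lithiated benzoate 13 (not isolated), via second boronate complex 14 (not isolated), via 1,3-bis(boronic ester) 15 (not isolated)
Conditions: a) 3 (1.05 equiv), (+)-sparteine, s-BuLi (1.0 equiv), Et2O, −78 °C, 5 h; then 9 (1.0 equiv), −78 °C → 35 °C; b) the solution of 12 is cannulated onto 13 [from 8 (1.3 equiv), (+)-sparteine, s-BuLi, Et2O, −78 °C, 5 h], −78 °C → 35 °C; c) NaBO3·4H2O, THF/H2O, rt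
Reagents that add atoms: sodium perborate tetrahydrate (NaBO3·4H2O; anion drawn as its dimer, water of hydration left out), [Na+].[Na+].O[B-]1(O)OO[B-](O)(O)OO1
Why: (+)-Sparteine/s-BuLi removes the pro-R α-hydrogen of each benzoate (Hoppe-type enantioselective lithiation) to give the configurationally stable (R)-carbenoids 10 and 13; each adds to boron with retention, and in boronate complexes 11 and 14 the boron-bound CH2 group migrates to carbon with inversion while the benzoate leaves anti, so that C3–C4 (first stage) and then C4–C5 (second stage, the union of the two aryl-bearing halves) are formed stereospecifically before perborate replaces both C–B bonds by C–OH with retention. The closest known reaction type is the lithiation–borylation (Matteson-type 1,2-metallate rearrangement) in its two documented forms, unidirectional homologation of diborylmethane by a sparteine-ligated carbenoid and homologation of a 1,2-bis(boronic ester) at its primary boron, here telescoped. No ring is closed. C3 and C5 are each set by reagent control from (+)-sparteine, independently of one another, so the same diamine gives (3S,5S), the anti-diol. The step needs single addition to diborylmethane, which the bulk of the sparteine-ligated carbenoid secures because it cannot reach the second boron of anionic complex 11, and attack at the primary and not the secondary boron of 12, again secured by sterics. It also needs α-lithiation in preference to ring lithiation or carbonyl attack, secured by carbonyl-directed deprotonation, the shielding triisopropylphenyl group and the absence of a strong directing group on either ring (methoxy and bulky silyloxy only), with s-BuLi kept limiting in the first stage so that no carbenoid 10 is left to compete for 12.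

Step 7
Reactants: 16 (3S,5S)-1-[3-methoxy-4-(triisopropylsilyloxy)phenyl]-7-[3,5-dimethoxy-4-(triisopropylsilyloxy)phenyl]heptane-3,5-diol
Product: 17 (3S,5S)-1-(4-hydroxy-3-methoxyphenyl)-7-(4-hydroxy-3,5-dimethoxyphenyl)heptane-3,5-diol
Conditions: Bu4NF (TBAF, 2.5 equiv), AcOH (2.5 equiv), THF, 0 °C → rt
Reagents that add atoms: none
Why: Fluoride-mediated cleavage of both aryl silyl ethers (desilylation), buffered with acetic acid so that the electron-rich phenols are released without standing as phenoxides; the diol stereocentres are not touched.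

Compound list
1 | 3-(4-hydroxy-3-methoxyphenyl)propan-1-ol (dihydroconiferyl alcohol) | COc1cc(CCCO)ccc1O | starting material
2 | 3-(4-hydroxy-3-methoxyphenyl)propyl 2,4,6-triisopropylbenzoate | COc1cc(CCCOC(=O)c2c(C(C)C)cc(C(C)C)cc2C(C)C)ccc1O | intermediate
3 | 3-[3-methoxy-4-(triisopropylsilyloxy)phenyl]propyl 2,4,6-triisopropylbenzoate | COc1cc(CCCOC(=O)c2c(C(C)C)cc(C(C)C)cc2C(C)C)ccc1O[Si](C(C)C)(C(C)C)C(C)C | intermediate
4 | 4-allyl-2,6-dimethoxyphenol | COc1cc(CC=C)cc(OC)c1O | starting material
5 | (4-allyl-2,6-dimethoxyphenoxy)triisopropylsilane | COc1cc(CC=C)cc(OC)c1O[Si](C(C)C)(C(C)C)C(C)C | intermediate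
6 | 9-{3-[3,5-dimethoxy-4-(triisopropylsilyloxy)phenyl]propyl}-9-borabicyclo[3.3.1]nonane (not isolated) | COc1cc(CCCB2C3CCCC2CCC3)cc(OC)c1O[Si](C(C)C)(C(C)C)C(C)C | intermediate
7 | 3-[3,5-dimethoxy-4-(triisopropylsilyloxy)phenyl]propan-1-ol | COc1cc(CCCO)cc(OC)c1O[Si](C(C)C)(C(C)C)C(C)C | intermediate
8 | 3-[3,5-dimethoxy-4-(triisopropylsilyloxy)phenyl]propyl 2,4,6-triisopropylbenzoate | COc1cc(CCCOC(=O)c2c(C(C)C)cc(C(C)C)cc2C(C)C)cc(OC)c1O[Si](C(C)C)(C(C)C)C(C)C | intermediate
9 | bis(4,4,5,5-tetramethyl-1,3,2-dioxaborolan-2-yl)methane (diborylmethane) | CC1(C)OB(CB2OC(C)(C)C(C)(C)O2)OC1(C)C | starting material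
10 | (R)-1-lithio-3-[3-methoxy-4-(triisopropylsilyloxy)phenyl]propyl 2,4,6-triisopropylbenzoate, as its (+)-sparteine complex (not isolated) | COc1cc(CC[C@H](OC(=O)c2c(C(C)C)cc(C(C)C)cc2C(C)C)[Li])ccc1O[Si](C(C)C)(C(C)C)C(C)C | intermediate
11 | lithium boronate complex from 10 and 9: tetracoordinate boron bearing the (R)-1-(triisopropylbenzoyloxy)-3-arylpropyl group and the CH2B(pinacolato) group (not isolated) | [Li+].COc1cc(CC[C@H](OC(=O)c2c(C(C)C)cc(C(C)C)cc2C(C)C)[B-]2(CB3OC(C)(C)C(C)(C)O3)OC(C)(C)C(C)(C)O2)ccc1O[Si](C(C)C)(C(C)C)C(C)C | intermediate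
12 | (R)-2,2'-{4-[3-methoxy-4-(triisopropylsilyloxy)phenyl]butane-1,2-diyl}bis(4,4,5,5-tetramethyl-1,3,2-dioxaborolane) (not isolated) | COc1cc(CC[C@H](B2OC(C)(C)C(C)(C)O2)CB2OC(C)(C)C(C)(C)O2)ccc1O[Si](C(C)C)(C(C)C)C(C)C | intermediate
13 | (R)-1-lithio-3-[3,5-dimethoxy-4-(triisopropylsilyloxy)phenyl]propyl 2,4,6-triisopropylbenzoate, as its (+)-sparteine complex (not isolated) | COc1cc(CC[C@H](OC(=O)c2c(C(C)C)cc(C(C)C)cc2C(C)C)[Li])cc(OC)c1O[Si](C(C)C)(C(C)C)C(C)C | intermediate
14 | lithium boronate complex from 13 and the primary boron of 12, (R) at both stereocentres (not isolated) | [Li+].COc1cc(CC[C@H](B2OC(C)(C)C(C)(C)O2)C[B-]2(OC(C)(C)C(C)(C)O2)[C@@H](OC(=O)c2c(C(C)C)cc(C(C)C)cc2C(C)C)CCc2cc(OC)c(O[Si](C(C)C)(C(C)C)C(C)C)c(OC)c2)ccc1O[Si](C(C)C)(C(C)C)C(C)C | intermediate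
15 | 2,2'-{(3S,5S)-1-[3-methoxy-4-(triisopropylsilyloxy)phenyl]-7-[3,5-dimethoxy-4-(triisopropylsilyloxy)phenyl]heptane-3,5-diyl}bis(4,4,5,5-tetramethyl-1,3,2-dioxaborolane) (not isolated) | COc1cc(CC[C@H](B2OC(C)(C)C(C)(C)O2)C[C@@H](B2OC(C)(C)C(C)(C)O2)CCc2cc(OC)c(O[Si](C(C)C)(C(C)C)C(C)C)c(OC)c2)ccc1O[Si](C(C)C)(C(C)C)C(C)C | intermediate
16 | (3S,5S)-1-[3-methoxy-4-(triisopropylsilyloxy)phenyl]-7-[3,5-dimethoxy-4-(triisopropylsilyloxy)phenyl]heptane-3,5-diol | COc1cc(CC[C@H](O)C[C@@H](O)CCc2cc(OC)c(O[Si](C(C)C)(C(C)C)C(C)C)c(OC)c2)ccc1O[Si](C(C)C)(C(C)C)C(C)C | intermediate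
17 | (3S,5S)-1-(4-hydroxy-3-methoxyphenyl)-7-(4-hydroxy-3,5-dimethoxyphenyl)heptane-3,5-diol | COc1cc(CC[C@H](O)C[C@@H](O)CCc2cc(OC)c(O)c(OC)c2)ccc1O | target

Total step count: 7. Longest linear sequence: 5 steps (steps 3, 4, 5, 6, 7).

Steps most likely to fail

Step 6. What may go wrong: loss of site control in the telescoped sequence (incomplete 1,2-migration, a second homologation by the first carbenoid, attack at the secondary boron, lithiation of a ring), so that homologues arise that are hard to separate. The fallback makes the C4–C5 bond by an aldol addition and sets both stereocentres afterwards in one catalyst-controlled, stereoconvergent hydrogenation. It sets out from alcohol 7, which Dess–Martin periodinane (NaHCO3, CH2Cl2) should oxidise to 3-[3,5-dimethoxy-4-(triisopropylsilyloxy)phenyl]propanal F1. Commercial zingerone (CC(=O)CCc1ccc(O)c(OC)c1) is silylated (TIPSCl, imidazole, DMF) to 4-[3-methoxy-4-(triisopropylsilyloxy)phenyl]butan-2-one F2. LiN(iPr)2 in THF at −78 °C deprotonates its methyl group to the kinetic lithium enolate F3, which adds to F1 and, after NH4Cl quench, should give racemic 5-hydroxy-7-[3,5-dimethoxy-4-(triisopropylsilyloxy)phenyl]-1-[3-methoxy-4-(triisopropylsilyloxy)phenyl]heptan-3-one F4. A second Dess–Martin oxidation erases that stereocentre and gives 1-[3-methoxy-4-(triisopropylsilyloxy)phenyl]-7-[3,5-dimethoxy-4-(triisopropylsilyloxy)phenyl]heptane-3,5-dione F5. Hydrogenation with RuCl2[(S)-BINAP] (H2, 50 atm, MeOH/CH2Cl2, 50 °C; Noyori reduction of 1,3-diketones) should then give the anti-(3S,5S)-diol, and the fallback comes back to the route at 16.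

Step 1. What may go wrong: alkylation of the free phenol oxygen by the activated primary alcohol of a second molecule (aryl ether oligomers), because the bulky carboxylate is a slow nucleophile. The fallback reverses the order of protection and esterification. It sets out from 1: NaH (1.0 equiv, THF, 0 °C) should deprotonate only the phenol to the sodium phenoxide F6, which TIPSCl silylates on oxygen to give 3-[3-methoxy-4-(triisopropylsilyloxy)phenyl]propan-1-ol F7. Mitsunobu esterification of F7 with 2,4,6-triisopropylbenzoic acid (PPh3, DIAD, THF), now without a competing phenol, comes back to the route at 3.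

Step 5. What may go wrong: sluggish displacement at the alkoxyphosphonium ion by the hindered carboxylate, with incomplete conversion and a product that is hard to free from phosphine oxide and hydrazide. The fallback replaces alkylation of the carboxylate by acyl transfer: it sets out from alcohol 7, which is acylated with 2,4,6-triisopropylbenzoyl chloride (pyridine, DMAP, 60 °C), and comes back to the route at 8 without any new compound.

Further compounds
F1 | step 6 | 3-[3,5-dimethoxy-4-(triisopropylsilyloxy)phenyl]propanal | O=CCCc1cc(OC)c(O[Si](C(C)C)(C(C)C)C(C)C)c(OC)c1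
F2 | step 6 | 4-[3-methoxy-4-(triisopropylsilyloxy)phenyl]butan-2-one | CC(=O)CCc1ccc(O[Si](C(C)C)(C(C)C)C(C)C)c(OC)c1
F3 | step 6 | lithium 4-[3-methoxy-4-(triisopropylsilyloxy)phenyl]but-1-en-2-olate | [Li]OC(=C)CCc1ccc(O[Si](C(C)C)(C(C)C)C(C)C)c(OC)c1
F4 | step 6 | racemic 5-hydroxy-7-[3,5-dimethoxy-4-(triisopropylsilyloxy)phenyl]-1-[3-methoxy-4-(triisopropylsilyloxy)phenyl]heptan-3-one | COc1cc(CCC(=O)CC(O)CCc2cc(OC)c(O[Si](C(C)C)(C(C)C)C(C)C)c(OC)c2)ccc1O[Si](C(C)C)(C(C)C)C(C)C
F5 | step 6 | 1-[3-methoxy-4-(triisopropylsilyloxy)phenyl]-7-[3,5-dimethoxy-4-(triisopropylsilyloxy)phenyl]heptane-3,5-dione | COc1cc(CCC(=O)CC(=O)CCc2cc(OC)c(O[Si](C(C)C)(C(C)C)C(C)C)c(OC)c2)ccc1O[Si](C(C)C)(C(C)C)C(C)C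
F6 | step 1 | sodium 4-(3-hydroxypropyl)-2-methoxyphenolate | [Na+].COc1cc(CCCO)ccc1[O-]
F7 | step 1 | 3-[3-methoxy-4-(triisopropylsilyloxy)phenyl]propan-1-ol | COc1cc(CCCO)ccc1O[Si](C(C)C)(C(C)C)C(C)C
F0 | step 5 | none | none
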